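Numbering: isoflavan numbering. Ring A is the benzo ring (C4a–C8a), ring C the pyran ring (O1–C4), and ring B the quinone ring (C1'–C6', C1' on C3, carbonyls C2' and C5', methoxy groups on C3' and C4').
Cuts: the quinone is traced back, through O-methylation at C3' and oxidative loss of a helper methyl at C2', to a 2,4-dimethoxyresorcinol. That ring is cut at C1'–C2' and C4'–C5' into a 3-(chromen-3-yl)propiolate (C1', C6', C5') and 1,3-dimethoxyacetone (C2', C3', C4').
Enabling feature: ring B carries oxygen on four neighbouring carbons C2'–C5'. At the phenol level C2'–C3'–C4' is a symmetric MeO–C–C(O)–C–OMe unit, and C5'(=O)–C6'H=C1' is a β-substituted propiolate, so only one orientation of union exists.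
Forward order: ring A is bought, para-hydroxylated and masked. Ring C is closed with acrolein, the formyl group is turned into the alkynoate, and ring B is built last from open-chain carbon by a (3+3) benzannulation.
Stereochemistry: C3 is the only stereocentre. It is set after ring B exists, by iridium-catalysed asymmetric hydrogenation of C3=C4 of the isoflav-3-ene, so no base-labile stereocentre passes through the anionic key step.
End game: only ring B has free phenols, so PhI(OAc)2 can attack only that ring. Ring A stays masked as its MOM ether until the last step.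

Key step: step 6

Assumption: the (R)-configured phosphinooxazoline ligand is taken to deliver hydrogen to the face of C3=C4 that gives 3S; if the sense is the opposite on this substrate, the enantiomeric ligand is used.

Step 1
Reactants: 1 2-hydroxy-3,4-dimethoxybenzaldehyde
Product: 3 2,5-dihydroxy-3,4-dimethoxybenzaldehyde, via aryl sulfate 2 (not isolated)
Conditions: K2S2O8, aq. NaOH, 0–20 °C; then aq. HCl, 80 °C
Reagents that add atoms: potassium peroxodisulfate, [K+].[K+].[O-]S(=O)(=O)OOS(=O)(=O)[O-]
Why: Elbs persulfate oxidation, in which the phenoxide of 1 attacks the peroxide oxygen through C5, the free position para to the phenoxide oxygen, and acid hydrolysis of the aryl sulfate 2 frees the hydroquinone while the formyl group survives, as in the conversion of salicylaldehydes into gentisaldehydes.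

Step 2
Reactants: 3 2,5-dihydroxy-3,4-dimethoxybenzaldehyde
Product: 4 2-hydroxy-3,4-dimethoxy-5-(methoxymethoxy)benzaldehyde
Conditions: MOMCl (1.05 equiv), i-Pr2NEt, CH2Cl2, 0 °C
Reagents that add atoms: chloromethyl methyl ether, COCCl
Why: Selective O-alkylation (acetal protection), in which the C2 hydroxyl is held in a hydrogen bond to the formyl oxygen and is the weaker nucleophile, so that the C5 hydroxyl should react alone.

Step 3
Reactants: 4 2-hydroxy-3,4-dimethoxy-5-(methoxymethoxy)benzaldehyde; 5 acrolein
Product: 6 7,8-dimethoxy-6-(methoxymethoxy)-2H-chromene-3-carbaldehyde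
Conditions: K2CO3, 1,4-dioxane, 100 °C
Reagents that add atoms: none
Why: Domino oxa-Michael addition and intramolecular aldol condensation, the standard route from salicylaldehydes to 2H-chromene-3-carbaldehydes, closes ring C (O1–C2 and C3–C4) and leaves the base-stable MOM ether untouched.

Step 4
Reactants: 6 7,8-dimethoxy-6-(methoxymethoxy)-2H-chromene-3-carbaldehyde
Product: 7 3-(2,2-dibromoethenyl)-7,8-dimethoxy-6-(methoxymethoxy)-2H-chromene
Conditions: CBr4, PPh3, Et3N, CH2Cl2, 0 °C
Reagents that add atoms: carbon tetrabromide, BrC(Br)(Br)Br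
Why: Corey–Fuchs dibromoolefination (a Wittig-type reaction of Ph3P=CBr2) works on enals without conjugate addition, and the Et3N buffer protects the acetal from the bromophosphonium by-product.

Step 5
Reactants: 7 3-(2,2-dibromoethenyl)-7,8-dimethoxy-6-(methoxymethoxy)-2H-chromene
Product: 9 methyl 3-[7,8-dimethoxy-6-(methoxymethoxy)-2H-chromen-3-yl]prop-2-ynoate, via lithium acetylide 8 (not isolated)
Conditions: n-BuLi (2.1 equiv), THF, −78 °C; then ClCO2Me, −78 → 0 °C
Reagents that add atoms: methyl chloroformate, COC(=O)Cl; n-butyllithium, [Li]CCCC (supplies the lithium of 8)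
Why: Second stage of the Corey–Fuchs sequence (bromine–lithium exchange and Fritsch–Buttenberg–Wiechell rearrangement) followed by C-acylation of the acetylide, run at −78 °C, where ortho-lithiation next to the MOM ether is too slow to compete.

Step 6
Reactants: 9 methyl 3-[7,8-dimethoxy-6-(methoxymethoxy)-2H-chromen-3-yl]prop-2-ynoate; 10 1,3-dimethoxypropan-2-one
Product: 12 5-[7,8-dimethoxy-6-(methoxymethoxy)-2H-chromen-3-yl]-2,4-dimethoxybenzene-1,3-diol, via keto enoate 11 (not isolated)
Conditions: 10 (2 equiv), NaH (4 equiv), THF, 0 °C; then 9, 0 → 65 °C, argon; AcOH quench, 0 °C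
Reagents that add atoms: none
Why: Proposed new method: the sodium enolate of the symmetric ketone 10 adds through one of its two MeO–CH2 carbons to the alkyne carbon of 9 that carries the chromene (Michael addition, bond C1'–C2'), proton shifts give the delocalised enolate of 11, whose C1'=C6' geometry equilibrates, and the other MeO–CH2 carbon is then acylated by the ester (Claisen condensation, bond C4'–C5', loss of methoxide), after which the cyclohexenedione tautomerises to the resorcinol 12. The closest known reaction types are the Michael–Dieckmann synthesis of resorcinols from dimethyl 3-oxoglutarate and 2-alkynoates and the consecutive Michael–Claisen synthesis of cyclohexane-1,3-diones from acetone derivatives and acrylates, and the new element is a 1,3-dialkoxyacetone, activated only by its ether oxygens, as the three-carbon double nucleophile. Ring B closes by a 6-(enolendo)-exo-trig acylation, and the step leaves no stereocentre, because C2', stereogenic in 11, becomes an arene carbon. Orientation needs no control, since the two nucleophilic carbons of 10 are equivalent and 9 offers exactly one conjugate acceptor carbon and one acyl carbon. The step needs C- over O-acylation, which is secured because O-acylation is reversed by the methoxide set free in the flask whereas C-acylation ends in an aromatic bis-phenoxide that drains the equilibrium. It also needs 1,4- over 1,6-addition and no proton loss next to the alkyne, which are secured because C4 is the electron-rich end of a styrene fed by O1 and the 7-methoxy group and because C3 is kept sp2 at this stage, so that no allenoate can form and no stereocentre is exposed to base.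

Step 7
Reactants: 12 5-[7,8-dimethoxy-6-(methoxymethoxy)-2H-chromen-3-yl]-2,4-dimethoxybenzene-1,3-diol
Product: 13 5-[(3S)-7,8-dimethoxy-6-(methoxymethoxy)-3,4-dihydro-2H-chromen-3-yl]-2,4-dimethoxybenzene-1,3-diol
Conditions: [Ir(cod)((R)-t-Bu-PHOX)]BArF (BArF = B[3,5-(CF3)2C6H3]4, 2 mol %), H2 (50 bar), CH2Cl2, 25 °C
Reagents that add atoms: none
Why: Iridium-catalysed asymmetric hydrogenation of a trisubstituted aryl alkene, a reaction type shown on 3-aryl-2H-chromenes, in which the chiral P,N ligand blocks one face of C3=C4 so that hydrogen is delivered to the face that makes C3 S, while aryl ethers, the acetal and the phenols are not reduced.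

Step 8
Reactants: 13 5-[(3S)-7,8-dimethoxy-6-(methoxymethoxy)-3,4-dihydro-2H-chromen-3-yl]-2,4-dimethoxybenzene-1,3-diol
Product: 14 3-hydroxy-2-methoxy-5-[(3S)-7,8-dimethoxy-6-(methoxymethoxy)-3,4-dihydro-2H-chromen-3-yl]cyclohexa-2,5-diene-1,4-dione
Conditions: PhI(OAc)2 (1.05 equiv), MeCN/H2O 4:1, 0 °C
Reagents that add atoms: water, O
Why: Trivalent iodine oxidation of a 4-methoxyphenol to the para-quinone, in which the oxidant binds only free phenols, which ring B alone has, water adds at the methoxy-bearing C2' para to the C5' hydroxyl, methanol leaves and the C3' hydroxyl ends as a hydroxyquinone, with C3 untouched.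

Step 9
Reactants: 14 3-hydroxy-2-methoxy-5-[(3S)-7,8-dimethoxy-6-(methoxymethoxy)-3,4-dihydro-2H-chromen-3-yl]cyclohexa-2,5-diene-1,4-dione
Product: 15 2,3-dimethoxy-5-[(3S)-7,8-dimethoxy-6-(methoxymethoxy)-3,4-dihydro-2H-chromen-3-yl]cyclohexa-2,5-diene-1,4-dione
Conditions: TMSCHN2 (1.1 equiv), toluene/MeOH 4:1, 0 °C
Reagents that add atoms: (trimethylsilyl)diazomethane, C[Si](C)(C)C=[N+]=[N-]
Why: Diazoalkane O-methylation of a vinylogous carboxylic acid, in which the acidic hydroxyquinone protonates the reagent and is methylated faster than the quinone C=C can undergo dipolar cycloaddition, under neutral conditions that cannot enolise C3.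

Step 10
Reactants: 15 2,3-dimethoxy-5-[(3S)-7,8-dimethoxy-6-(methoxymethoxy)-3,4-dihydro-2H-chromen-3-yl]cyclohexa-2,5-diene-1,4-dione
Product: 16 5-[(3S)-6-hydroxy-7,8-dimethoxy-3,4-dihydro-2H-chromen-3-yl]-2,3-dimethoxycyclohexa-2,5-diene-1,4-dione (target)
Conditions: p-TsOH·H2O (0.2 equiv), MeOH, 40 °C
Reagents that add atoms: none
Why: Acid-catalysed acetal exchange with methanol removes the MOM group, the acid has a non-nucleophilic counter-ion that cannot add to the quinone, any methoxy exchange on the quinone in methanol is degenerate, and C3 is configurationally stable in acid.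

Compound list
1 | 2-hydroxy-3,4-dimethoxybenzaldehyde | COc1ccc(C=O)c(O)c1OC | starting material
2 | potassium 5-formyl-4-hydroxy-2,3-dimethoxyphenyl sulfate | COc1c(OC)c(O)c(C=O)cc1OS(=O)(=O)[O-].[K+] | intermediate
3 | 2,5-dihydroxy-3,4-dimethoxybenzaldehyde | COc1c(O)cc(C=O)c(O)c1OC | intermediate
4 | 2-hydroxy-3,4-dimethoxy-5-(methoxymethoxy)benzaldehyde | COCOc1cc(C=O)c(O)c(OC)c1OC | intermediate
5 | acrolein (prop-2-enal) | C=CC=O | starting material
6 | 7,8-dimethoxy-6-(methoxymethoxy)-2H-chromene-3-carbaldehyde | O=CC1=Cc2cc(OCOC)c(OC)c(OC)c2OC1 | intermediate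
7 | 3-(2,2-dibromoethenyl)-7,8-dimethoxy-6-(methoxymethoxy)-2H-chromene | BrC(Br)=CC1=Cc2cc(OCOC)c(OC)c(OC)c2OC1 | intermediate
8 | lithium [7,8-dimethoxy-6-(methoxymethoxy)-2H-chromen-3-yl]acetylide | [Li]C#CC1=Cc2cc(OCOC)c(OC)c(OC)c2OC1 | intermediate
9 | methyl 3-[7,8-dimethoxy-6-(methoxymethoxy)-2H-chromen-3-yl]prop-2-ynoate | COC(=O)C#CC1=Cc2cc(OCOC)c(OC)c(OC)c2OC1 | intermediate
10 | 1,3-dimethoxypropan-2-one (1,3-dimethoxyacetone) | COCC(=O)COC | starting material
11 | methyl (2Z)-3-[7,8-dimethoxy-6-(methoxymethoxy)-2H-chromen-3-yl]-4,6-dimethoxy-5-oxohex-2-enoate (racemic at C4, present as its sodium enolate) | COC(=O)/C=C(\C(OC)C(=O)COC)C1=Cc2cc(OCOC)c(OC)c(OC)c2OC1 | intermediate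
12 | 5-[7,8-dimethoxy-6-(methoxymethoxy)-2H-chromen-3-yl]-2,4-dimethoxybenzene-1,3-diol | COc1c(O)cc(C2=Cc3cc(OCOC)c(OC)c(OC)c3OC2)c(OC)c1O | intermediate
13 | 5-[(3S)-7,8-dimethoxy-6-(methoxymethoxy)-3,4-dihydro-2H-chromen-3-yl]-2,4-dimethoxybenzene-1,3-diol | COc1c(O)cc([C@H]2COc3c(cc(OCOC)c(OC)c3OC)C2)c(OC)c1O | intermediate
14 | 3-hydroxy-2-methoxy-5-[(3S)-7,8-dimethoxy-6-(methoxymethoxy)-3,4-dihydro-2H-chromen-3-yl]cyclohexa-2,5-diene-1,4-dione | COC1=C(O)C(=O)C([C@H]2COc3c(cc(OCOC)c(OC)c3OC)C2)=CC1=O | intermediate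
15 | 2,3-dimethoxy-5-[(3S)-7,8-dimethoxy-6-(methoxymethoxy)-3,4-dihydro-2H-chromen-3-yl]cyclohexa-2,5-diene-1,4-dione | COC1=C(OC)C(=O)C([C@H]2COc3c(cc(OCOC)c(OC)c3OC)C2)=CC1=O | intermediate
16 | 5-[(3S)-6-hydroxy-7,8-dimethoxy-3,4-dihydro-2H-chromen-3-yl]-2,3-dimethoxycyclohexa-2,5-diene-1,4-dione | COC1=C(OC)C(=O)C([C@H]2COc3c(cc(O)c(OC)c3OC)C2)=CC1=O | target

Total step count: 10. Longest linear sequence: 10 steps (1 to 16). Compounds 5 and 10 enter as purchased.

Steps most likely to fail

Step 6 (Proposed new method).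
- Risk: the weakly activated enolate may self-condense. It may attack the ester before the alkyne, or stall after O-acylation. The adduct anion may also add to a second alkynoate.
- Fallback: known chemistry that sets C3 first and builds ring B from a squarate. It sets out from 6 and comes back to the route at 15.
- NaBH4 in MeOH reduces 6 to the allylic alcohol [7,8-dimethoxy-6-(methoxymethoxy)-2H-chromen-3-yl]methanol F1.
- Hydroxyl-directed asymmetric hydrogenation with Ru(OAc)2(BINAP) and H2 in MeOH (ligand enantiomer chosen for 3S) gives [(3S)-7,8-dimethoxy-6-(methoxymethoxy)-3,4-dihydro-2H-chromen-3-yl]methanol F2.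
- Dess–Martin periodinane in CH2Cl2 gives (3R)-7,8-dimethoxy-6-(methoxymethoxy)-3,4-dihydro-2H-chromene-3-carbaldehyde F3.
- F3 is taken on at once with the Ohira–Bestmann reagent and K2CO3 in MeOH at 0 °C to give (3S)-3-ethynyl-7,8-dimethoxy-6-(methoxymethoxy)-3,4-dihydro-2H-chromene F4.
- Deprotonation with n-BuLi in THF at −78 °C and 1,2-addition to dimethyl squarate gives 4-{[(3S)-7,8-dimethoxy-6-(methoxymethoxy)-3,4-dihydro-2H-chromen-3-yl]ethynyl}-4-hydroxy-2,3-dimethoxycyclobut-2-en-1-one F5.
- Heating F5 in p-xylene at 138 °C should give 15 directly by the Moore rearrangement. The ring opens to the alkynyl ketene, closes to the six-membered diradical, and the hydroxyl hydrogen is transferred. A secondary alkyl group on the alkyne is the substituent type that leads to the quinone.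

Step 7.
- Risk: the free phenols and the ortho-methoxy group of ring B may bind the cationic iridium centre. That would slow the hydrogenation or erode facial selectivity. The acidic iridium hydrides may also cause loss of the acetal.
- Fallback: resolution in place of catalyst control. It sets out from 12 and comes back at 13.
- Hydrogenation of 12 over Pd/C in EtOAc gives racemic 5-[7,8-dimethoxy-6-(methoxymethoxy)-3,4-dihydro-2H-chromen-3-yl]-2,4-dimethoxybenzene-1,3-diol F6.
- The enantiomers of F6 are separated by preparative chromatography on a cellulose tris(3,5-dimethylphenylcarbamate) phase. The 3S enantiomer is 13.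

Step 8.
- Risk: the oxidised ring may be captured by water at C4' or C6' instead of C2', or the electron-rich ring may be overoxidised.
- Fallback: ring B is oxidised at the tetramethyl ether level after ring A has been deactivated. It sets out from 13 and comes back at 16.
- MeI and K2CO3 in acetone give (3S)-7,8-dimethoxy-6-(methoxymethoxy)-3-(2,3,4,5-tetramethoxyphenyl)-3,4-dihydro-2H-chromene F7.
- p-TsOH in MeOH removes the acetal to give (3S)-7,8-dimethoxy-3-(2,3,4,5-tetramethoxyphenyl)-3,4-dihydro-2H-chromen-6-ol F8.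
- Ac2O and pyridine give (3S)-7,8-dimethoxy-3-(2,3,4,5-tetramethoxyphenyl)-3,4-dihydro-2H-chromen-6-yl acetate F9, whose ring A is now the less electron-rich ring.
- (NH4)2Ce(NO3)6 in MeCN/H2O at 0 °C (tetravalent cerium) performs the oxidative demethylation known for 1,2,3,4-tetramethoxyarenes. It gives (3S)-3-(4,5-dimethoxy-3,6-dioxocyclohexa-1,4-dien-1-yl)-7,8-dimethoxy-3,4-dihydro-2H-chromen-6-yl acetate F10.
- Acid-catalysed methanolysis (p-TsOH, MeOH) then gives 16.

Further compounds
F1 | step 6 | [7,8-dimethoxy-6-(methoxymethoxy)-2H-chromen-3-yl]methanol | OCC1=Cc2cc(OCOC)c(OC)c(OC)c2OC1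
F2 | step 6 | [(3S)-7,8-dimethoxy-6-(methoxymethoxy)-3,4-dihydro-2H-chromen-3-yl]methanol | OC[C@H]1COc2c(cc(OCOC)c(OC)c2OC)C1
F3 | step 6 | (3R)-7,8-dimethoxy-6-(methoxymethoxy)-3,4-dihydro-2H-chromene-3-carbaldehyde | O=C[C@H]1COc2c(cc(OCOC)c(OC)c2OC)C1
F4 | step 6 | (3S)-3-ethynyl-7,8-dimethoxy-6-(methoxymethoxy)-3,4-dihydro-2H-chromene | C#C[C@H]1COc2c(cc(OCOC)c(OC)c2OC)C1
F5 | step 6 | 4-{[(3S)-7,8-dimethoxy-6-(methoxymethoxy)-3,4-dihydro-2H-chromen-3-yl]ethynyl}-4-hydroxy-2,3-dimethoxycyclobut-2-en-1-one (both carbinol epimers) | COC1=C(OC)C(O)(C#C[C@H]2COc3c(cc(OCOC)c(OC)c3OC)C2)C1=O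
F6 | step 7 | racemic 5-[7,8-dimethoxy-6-(methoxymethoxy)-3,4-dihydro-2H-chromen-3-yl]-2,4-dimethoxybenzene-1,3-diol | COc1c(O)cc(C2COc3c(cc(OCOC)c(OC)c3OC)C2)c(OC)c1O
F7 | step 8 | (3S)-7,8-dimethoxy-6-(methoxymethoxy)-3-(2,3,4,5-tetramethoxyphenyl)-3,4-dihydro-2H-chromene | COc1cc([C@H]2COc3c(cc(OCOC)c(OC)c3OC)C2)c(OC)c(OC)c1OC
F8 | step 8 | (3S)-7,8-dimethoxy-3-(2,3,4,5-tetramethoxyphenyl)-3,4-dihydro-2H-chromen-6-ol | COc1cc([C@H]2COc3c(cc(O)c(OC)c3OC)C2)c(OC)c(OC)c1OC
F9 | step 8 | (3S)-7,8-dimethoxy-3-(2,3,4,5-tetramethoxyphenyl)-3,4-dihydro-2H-chromen-6-yl acetate | COc1cc([C@H]2COc3c(cc(OC(C)=O)c(OC)c3OC)C2)c(OC)c(OC)c1OC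
F10 | step 8 | (3S)-3-(4,5-dimethoxy-3,6-dioxocyclohexa-1,4-dien-1-yl)-7,8-dimethoxy-3,4-dihydro-2H-chromen-6-yl acetate | COC1=C(OC)C(=O)C([C@H]2COc3c(cc(OC(C)=O)c(OC)c3OC)C2)=CC1=O
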